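## Retrosynthetic overview

1. Atom numbers are those of the target's bicyclo[3.2.1]oct-3-ene-2,8-dione skeleton: C1 (CH bridgehead), C2 (C=O), C3 (C–OMe), C4 (=CH), C5 (allyl-bearing bridgehead), C6 (CH–CH3), C7 (CH–aryl), C8 (bridging C=O).
2. Kadsurenin D ⇐ oxidation at C8 ⇐ Stork–Danheiser transposition (removes an auxiliary oxygen at C4) ⇐ bicyclic 4-hydroxy-enedione 12.
3. 12 ⇐ one-pot double Claisen (Dieckmann) condensation of acyclic keto-malonate 10, cutting C5–C8 and C2–C3 together. The cyclopentanone ring (C1, C5, C6, C7, C8) closes first, then the six-membered ring (C1–C5 plus C8), so both bridges of the bicyclo[3.2.1]octane are made in one operation.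
4. Enabling feature: C1–H lies between the C2 and C8 carbonyls (a 2-substituted malonyl unit), and C3 and C5 are the α and α′ carbons of a temporary C4 ketone. Both new bonds are therefore enolate acylations, and C5 and C1 are relayed from C6/C7.
5. 10 ⇐ catalytic enantioselective Michael addition of propanal to an arylidene malonate (sets C7 and C6), one-carbon homologation with Claisen allylation, then methoxymethyl addition and oxidation.

Key step: step 7

## Route

Step 1
Reactants: 1 3,4-dimethoxybenzaldehyde; 2 dimethyl malonate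
Product: 3 dimethyl 2-[(3,4-dimethoxyphenyl)methylidene]propanedioate
Conditions: piperidine (cat.), AcOH (cat.), toluene, reflux, Dean–Stark
Reagents that add atoms: none
Why: Knoevenagel condensation of a non-enolisable aryl aldehyde with an active methylene compound, driven by azeotropic removal of water.

Step 2
Reactants: 3 dimethyl 2-[(3,4-dimethoxyphenyl)methylidene]propanedioate; 4 propanal
Product: 5 dimethyl 2-[(1R,2R)-1-(3,4-dimethoxyphenyl)-2-methyl-3-oxopropyl]propanedioate
Conditions: (S)-α,α-diphenylprolinol trimethylsilyl ether (10 mol %), PhCO2H (10 mol %), CHCl3, 4 °C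
Reagents that add atoms: none
Why: Enamine-catalysed (Hayashi–Jørgensen) Michael addition in which the face-shielded (E)-enamine of propanal adds to the arylidene malonate through the acyclic synclinal transition state, which should set the aryl-bearing centre (C7) and the methyl-bearing centre (C6) syn and (R,R), by analogy with nitroalkene acceptors.

Step 3
Reactants: 5 dimethyl 2-[(1R,2R)-1-(3,4-dimethoxyphenyl)-2-methyl-3-oxopropyl]propanedioate
Product: 6 dimethyl 2-[(1R,2R)-1-(3,4-dimethoxyphenyl)-4-methoxy-2-methylbut-3-en-1-yl]propanedioate (E/Z mixture)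
Conditions: MeOCH2PPh3Cl, KOt-Bu, THF, −78 → 0 °C (excess ylide, inverse addition)
Reagents that add atoms: (methoxymethyl)triphenylphosphonium chloride, COC[P+](c1ccccc1)(c1ccccc1)c1ccccc1.[Cl-]
Why: Wittig olefination with the methoxymethylene ylide (one-carbon aldehyde homologation), run cold so that the aldehyde should be consumed before its α-centre can epimerise; the enol ether geometry is irrelevant.

Step 4
Reactants: 6 dimethyl 2-[(1R,2R)-1-(3,4-dimethoxyphenyl)-4-methoxy-2-methylbut-3-en-1-yl]propanedioate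
Product: 8 dimethyl 2-[(1R,2R)-1-(3,4-dimethoxyphenyl)-3-formyl-2-methylhex-5-en-1-yl]propanedioate (C3 epimers), via allyl enol ether 7 (not isolated)
Conditions: allyl alcohol (5 equiv), PPTS (5 mol %), xylene, 80 → 140 °C, MeOH distilled off
Reagents that add atoms: allyl alcohol, C=CCO
Why: Acid-catalysed enol ether exchange followed by Claisen rearrangement ([3,3]) should deliver the allyl group to the future C5; its configuration does not matter because this centre is re-enolised in step 7.

Step 5
Reactants: 8 dimethyl 2-[(1R,2R)-1-(3,4-dimethoxyphenyl)-3-formyl-2-methylhex-5-en-1-yl]propanedioate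
Product: 9 dimethyl 2-[(1R,2R)-1-(3,4-dimethoxyphenyl)-3-(1-hydroxy-2-methoxyethyl)-2-methylhex-5-en-1-yl]propanedioate (diastereomer mixture)
Conditions: Bu3SnCH2OMe, n-BuLi, THF, −78 °C; then 8; then H2O
Reagents that add atoms: tributyl(methoxymethyl)stannane, CCCC[Sn](CCCC)(CCCC)COC
Why: Still's α-alkoxy organolithium (Sn–Li exchange) should add to the aldehyde at −78 °C while the malonate is held as its lithium enolate; the carbinol configuration is erased in the next step.

Step 6
Reactants: 9 dimethyl 2-[(1R,2R)-1-(3,4-dimethoxyphenyl)-3-(1-hydroxy-2-methoxyethyl)-2-methylhex-5-en-1-yl]propanedioate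
Product: 10 dimethyl 2-[(1R,2R)-1-(3,4-dimethoxyphenyl)-3-(2-methoxyacetyl)-2-methylhex-5-en-1-yl]propanedioate (C3 epimers)
Conditions: Dess–Martin periodinane, NaHCO3, CH2Cl2, 0 °C → rt
Reagents that add atoms: none
Why: Dess–Martin oxidation of a secondary alcohol under buffered, non-basic conditions.

Step 7
Reactants: 10 dimethyl 2-[(1R,2R)-1-(3,4-dimethoxyphenyl)-3-(2-methoxyacetyl)-2-methylhex-5-en-1-yl]propanedioate
Product: 12 (1S,5S,6R,7R)-7-(3,4-dimethoxyphenyl)-4-hydroxy-3-methoxy-6-methyl-5-(prop-2-en-1-yl)bicyclo[3.2.1]oct-3-ene-2,8-dione (enol form of the 2,4,8-trione), via cyclopentanone keto ester 11 (not isolated)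
Conditions: NaOMe (2.5 equiv), MeOH, 0 °C → reflux; then 1 M HCl
Reagents that add atoms: none
Why: Double Claisen (Dieckmann-type) condensation: the ketone enolate at the allyl-bearing α-carbon attacks one malonate ester to form C5–C8 and close the cyclopentanone (5-(enolexo)-exo-trig; 11 is held as its β-keto ester enolate), then the α′-enolate at the methoxy-bearing carbon attacks the remaining ester to form C2–C3 (6-(enolendo)-exo-trig), and the sequence is pulled forward by deprotonation of the resulting 2-methoxy-1,3-diketone. The closest known reactions are the alkoxide cyclisation of keto-malonates to cyclohexane-1,3-diones and Dieckmann closures of bridged polyketide triones, i.e. an intramolecular version of the Effenberger α,α′-annulation. The quaternary centre C5 is set in the first closure under substrate control from C6/C7, and C1 follows because the three-carbon bridge can only span the cyclopentanone cis; C1 stays epimerisable until the second closure. Since the first Claisen is reversible under alkoxide and the second closure is much easier when the aryl group ends exo, the process should funnel to the (1S,5S,6R,7R) isomer. The step needs acylation at the more substituted α-carbon first (five- versus seven-membered ring) and survival of the methoxyacetyl arm against retro-Claisen cleavage (11 is an enolate and the second closure is intramolecular); the electron-rich arene is inert under these basic conditions.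

Step 8
Reactants: 12 (1S,5S,6R,7R)-7-(3,4-dimethoxyphenyl)-4-hydroxy-3-methoxy-6-methyl-5-(prop-2-en-1-yl)bicyclo[3.2.1]oct-3-ene-2,8-dione
Product: 13 (1R,5R,6R,7R)-6-(3,4-dimethoxyphenyl)-3,4-dimethoxy-7-methyl-1-(prop-2-en-1-yl)bicyclo[3.2.1]oct-3-ene-2,8-dione (new O-methyl on the oxygen at target C2)
Conditions: Me2SO4 (1.1 equiv), K2CO3, acetone, rt
Reagents that add atoms: dimethyl sulfate, COS(=O)(=O)OC
Why: O-methylation of the cyclic 1,3-diketone enolate should occur at the more accessible oxygen (on C2, remote from the quaternary C5), the regiochemistry known for unsymmetrical 4,4-disubstituted cyclohexane-1,3-diones used in Stork–Danheiser sequences.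

Step 9
Reactants: 13 (1R,5R,6R,7R)-6-(3,4-dimethoxyphenyl)-3,4-dimethoxy-7-methyl-1-(prop-2-en-1-yl)bicyclo[3.2.1]oct-3-ene-2,8-dione
Product: 15 (1S,5S,6R,7R)-7-(3,4-dimethoxyphenyl)-8-hydroxy-3-methoxy-6-methyl-5-(prop-2-en-1-yl)bicyclo[3.2.1]oct-3-en-2-one (C8 epimers), via diol enol ether 14 (not isolated)
Conditions: LiAlH4, THF, −78 → 0 °C; then 1 M HCl, THF, rt
Reagents that add atoms: water, O
Why: Stork–Danheiser transposition: 1,2-hydride addition to the vinylogous ester carbonyl (C4), then acid-induced loss of water and enol ether hydrolysis, should unveil the C2 ketone and the C3=C4 double bond; the C8 ketone is reduced as well and is restored in step 10, and no stereocentre of the target is touched.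

Step 10
Reactants: 15 (1S,5S,6R,7R)-7-(3,4-dimethoxyphenyl)-8-hydroxy-3-methoxy-6-methyl-5-(prop-2-en-1-yl)bicyclo[3.2.1]oct-3-en-2-one
Product: 16 kadsurenin D, (1S,5S,6R,7R)-7-(3,4-dimethoxyphenyl)-3-methoxy-6-methyl-5-(prop-2-en-1-yl)bicyclo[3.2.1]oct-3-ene-2,8-dione
Conditions: Dess–Martin periodinane, NaHCO3, CH2Cl2, rt
Reagents that add atoms: none
Why: Dess–Martin oxidation of the bridging secondary alcohol to the C8 ketone under neutral conditions that should leave the non-enolisable β-diketone intact.

## Compound list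

1 | 3,4-dimethoxybenzaldehyde | COc1ccc(C=O)cc1OC | starting material
2 | dimethyl malonate | COC(=O)CC(=O)OC | starting material
3 | dimethyl 2-[(3,4-dimethoxyphenyl)methylidene]propanedioate | COC(=O)C(=Cc1ccc(OC)c(OC)c1)C(=O)OC | intermediate
4 | propanal | CCC=O | starting material
5 | dimethyl 2-[(1R,2R)-1-(3,4-dimethoxyphenyl)-2-methyl-3-oxopropyl]propanedioate | COC(=O)C(C(=O)OC)[C@H](c1ccc(OC)c(OC)c1)[C@@H](C)C=O | intermediate
6 | dimethyl 2-[(1R,2R)-1-(3,4-dimethoxyphenyl)-4-methoxy-2-methylbut-3-en-1-yl]propanedioate (E/Z mixture) | COC(=O)C(C(=O)OC)[C@H](c1ccc(OC)c(OC)c1)[C@@H](C)C=COC | intermediate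
7 | dimethyl 2-[(1R,2R)-1-(3,4-dimethoxyphenyl)-2-methyl-4-(prop-2-en-1-yloxy)but-3-en-1-yl]propanedioate (not isolated) | COC(=O)C(C(=O)OC)[C@H](c1ccc(OC)c(OC)c1)[C@@H](C)C=COCC=C | intermediate
8 | dimethyl 2-[(1R,2R)-1-(3,4-dimethoxyphenyl)-3-formyl-2-methylhex-5-en-1-yl]propanedioate (C3 epimers) | COC(=O)C(C(=O)OC)[C@H](c1ccc(OC)c(OC)c1)[C@@H](C)C(CC=C)C=O | intermediate
9 | dimethyl 2-[(1R,2R)-1-(3,4-dimethoxyphenyl)-3-(1-hydroxy-2-methoxyethyl)-2-methylhex-5-en-1-yl]propanedioate (diastereomer mixture) | COC(=O)C(C(=O)OC)[C@H](c1ccc(OC)c(OC)c1)[C@@H](C)C(CC=C)C(O)COC | intermediate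
10 | dimethyl 2-[(1R,2R)-1-(3,4-dimethoxyphenyl)-3-(2-methoxyacetyl)-2-methylhex-5-en-1-yl]propanedioate (C3 epimers) | COC(=O)C(C(=O)OC)[C@H](c1ccc(OC)c(OC)c1)[C@@H](C)C(CC=C)C(=O)COC | intermediate
11 | methyl (1S,3R,4R,5R)-5-(3,4-dimethoxyphenyl)-3-(2-methoxyacetyl)-4-methyl-2-oxo-3-(prop-2-en-1-yl)cyclopentane-1-carboxylate (present as its enolate, not isolated) | C=CC[C@]1(C(=O)COC)C(=O)[C@@H](C(=O)OC)[C@H](c2ccc(OC)c(OC)c2)[C@H]1C | intermediate
12 | (1S,5S,6R,7R)-7-(3,4-dimethoxyphenyl)-4-hydroxy-3-methoxy-6-methyl-5-(prop-2-en-1-yl)bicyclo[3.2.1]oct-3-ene-2,8-dione | C=CC[C@]12C(O)=C(OC)C(=O)[C@H](C1=O)[C@H](c1ccc(OC)c(OC)c1)[C@H]2C | intermediate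
13 | (1R,5R,6R,7R)-6-(3,4-dimethoxyphenyl)-3,4-dimethoxy-7-methyl-1-(prop-2-en-1-yl)bicyclo[3.2.1]oct-3-ene-2,8-dione | C=CC[C@]12C(=O)C(OC)=C(OC)[C@H](C1=O)[C@H](c1ccc(OC)c(OC)c1)[C@H]2C | intermediate
14 | 7-(3,4-dimethoxyphenyl)-2,3-dimethoxy-6-methyl-5-(prop-2-en-1-yl)bicyclo[3.2.1]oct-2-ene-4,8-diol (target numbering; ring stereocentres as in 13, carbinol epimers, not isolated) | C=CC[C@]12C(O)C(OC)=C(OC)[C@H](C1O)[C@H](c1ccc(OC)c(OC)c1)[C@H]2C | intermediate
15 | (1S,5S,6R,7R)-7-(3,4-dimethoxyphenyl)-8-hydroxy-3-methoxy-6-methyl-5-(prop-2-en-1-yl)bicyclo[3.2.1]oct-3-en-2-one (C8 epimers) | C=CC[C@]12C=C(OC)C(=O)[C@H](C1O)[C@H](c1ccc(OC)c(OC)c1)[C@H]2C | intermediate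
16 | kadsurenin D, (1S,5S,6R,7R)-7-(3,4-dimethoxyphenyl)-3-methoxy-6-methyl-5-(prop-2-en-1-yl)bicyclo[3.2.1]oct-3-ene-2,8-dione | C=CC[C@]12C=C(OC)C(=O)[C@H](C1=O)[C@H](c1ccc(OC)c(OC)c1)[C@H]2C | target

## Step count and risks

Total step count: 10. Longest linear sequence: 10 steps (from 3,4-dimethoxybenzaldehyde).

**Step 7 (key step).** What may go wrong: retro-Claisen cleavage that strips the methoxyacetyl arm from intermediate 11, and poor facial selectivity when the fully substituted enolate carbon (C5) is acylated. The fallback makes the same two bonds irreversibly by soft enolisation. It sets out from 10: saponification (LiOH, THF/H2O) would give the keto diacid F1; oxalyl chloride with catalytic DMF would convert it into the bis(acid chloride) F2, which is treated without isolation with MgBr2·OEt2 and i-Pr2NEt (CH2Cl2, 0 °C), so that the magnesium enolates of the ketone are C-acylated on both sides through the acyl ketene. Acidic work-up comes back to the route at 12.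

**Step 3.** What may go wrong: epimerisation at the aldehyde α-carbon (C6) or retro-Michael fragmentation once the basic ylide has deprotonated the malonate. The fallback avoids base while C6 is still α to a carbonyl. It sets out from 5: Takai–Lombardo methylenation (Zn, CH2Br2, TiCl4) would give the alkene F3; hydroboration–oxidation (9-BBN, then NaBO3) the primary alcohol F4; Dess–Martin oxidation the homologated aldehyde F5; condensation with pyrrolidine the enamine F6, which is allylated with allyl bromide (Stork enamine alkylation via N-allylation and aza-Claisen shift) and hydrolysed. It comes back to the route at 8.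

**Step 8.** What may go wrong: poor discrimination between the two enol oxygens, so that the transposition in step 9 would deliver the regioisomeric enone. The fallback replaces methylation by kinetic silylation with a bulky reagent. It sets out from 12: TIPSOTf and 2,6-lutidine (CH2Cl2, −78 °C) should silylate only the unhindered oxygen to give the vinylogous silyl ester F7, which is reduced with LiAlH4 and treated with aqueous HCl exactly as in step 9. It comes back to the route at 15.

## Further compounds

F1 | step 7 | 2-[(1R,2R)-1-(3,4-dimethoxyphenyl)-3-(2-methoxyacetyl)-2-methylhex-5-en-1-yl]propanedioic acid | OC(=O)C(C(=O)O)[C@H](c1ccc(OC)c(OC)c1)[C@@H](C)C(CC=C)C(=O)COC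
F2 | step 7 | 2-[(1R,2R)-1-(3,4-dimethoxyphenyl)-3-(2-methoxyacetyl)-2-methylhex-5-en-1-yl]propanedioyl dichloride | ClC(=O)C(C(Cl)=O)[C@H](c1ccc(OC)c(OC)c1)[C@@H](C)C(CC=C)C(=O)COC
F3 | step 3 | dimethyl 2-[(1R,2S)-1-(3,4-dimethoxyphenyl)-2-methylbut-3-en-1-yl]propanedioate | COC(=O)C(C(=O)OC)[C@H](c1ccc(OC)c(OC)c1)[C@@H](C)C=C
F4 | step 3 | dimethyl 2-[(1R,2S)-1-(3,4-dimethoxyphenyl)-4-hydroxy-2-methylbutyl]propanedioate | COC(=O)C(C(=O)OC)[C@H](c1ccc(OC)c(OC)c1)[C@@H](C)CCO
F5 | step 3 | dimethyl 2-[(1R,2S)-1-(3,4-dimethoxyphenyl)-2-methyl-4-oxobutyl]propanedioate | COC(=O)C(C(=O)OC)[C@H](c1ccc(OC)c(OC)c1)[C@@H](C)CC=O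
F6 | step 3 | dimethyl 2-[(1R,2R)-1-(3,4-dimethoxyphenyl)-2-methyl-4-(pyrrolidin-1-yl)but-3-en-1-yl]propanedioate | COC(=O)C(C(=O)OC)[C@H](c1ccc(OC)c(OC)c1)[C@@H](C)C=CN1CCCC1
F7 | step 8 | (1R,5R,6R,7R)-6-(3,4-dimethoxyphenyl)-3-methoxy-7-methyl-1-(prop-2-en-1-yl)-4-[tri(propan-2-yl)silyloxy]bicyclo[3.2.1]oct-3-ene-2,8-dione | C=CC[C@]12C(=O)C(OC)=C(O[Si](C(C)C)(C(C)C)C(C)C)[C@H](C1=O)[C@H](c1ccc(OC)c(OC)c1)[C@H]2C
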